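# Total synthesis plan for the target (18)

## The problem

- Compound 18 is a (2S)-flavanone (rings A and C, aryl ring B; unprimed and primed locants). Its ring B is bonded through C3' to C8'' of a flavone (rings A'' and C'', anisyl ring B''').
- The C3'–C8'' bond lies between three ortho substituents (4'-OH, 7''-OMe, O1''). C8'' also has to be told apart from the electronically similar C6''.
- C2 is the only stereocentre, so nothing in the molecule can control it. It is also labile: base or acid opens ring C by a retro-oxa-Michael reaction to the achiral chalcone, most easily once 4'-OH and 5-OH are free.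
- C2 must therefore be set late, by an external source of chirality, and may afterwards meet neutral conditions only.
- Six phenolic oxygens must be sorted into three methyl ethers (C7, C7'', C4''') and three free hydroxyls (C5, C5'', C4'). The two C rings differ in oxidation level. Both facts rule out any global redox or global (de)methylation step.
- The feature that is exploited lies in ring A''. The path O–C4'–C3'–C8''–C7''(–O) is the skeleton of a benzofuran-2(3H)-one: ring B, with C8'' as the acidic CH2 and C7'' as the lactone carbonyl.
- The remaining carbons C8a''–C4a''–C5''–C6'', together with ring C'', are the skeleton of a 3-acetyl-4H-pyran-4-one. Ring A'' can therefore be closed between two small heterocycles, and the crowded aryl–aryl bond never has to be made.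

## Retrosynthesis

**18 ⇒ 17.** No skeletal bond is cut. The three free hydroxyls of 18 are traced back to benzyl ethers in 17. Benzyl is preferred to acyl or acetal groups because it leaves under neutral hydrogenolysis, the only kind of last step that C2 tolerates. The forward reaction must spare the ring-bound C2–O1 bond and the C2''=C3'' bond.

**17 ⇒ 12 + 16.** The cut is C2–C1'.
- The neighbouring cut O1–C2 (chalcone closure) would create C2 under reversible conditions.
- The cut C3'–C8'' would join two crowded carbons next to a finished, labile stereocentre.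
- Cutting C2–C1' splits 17 into the achiral boronic acid 12 and the flat chromone 16, and makes the stereocentre in the bond-forming event itself.
- Boron at C1' is para to oxygen and meta to the bulky flavonyl group, hence unhindered.
- The forward reaction must give face selectivity at C2 under ligand control, in a medium too weakly basic to open ring C.

**12 ⇒ 11 ⇒ 10 ⇒ 9.** The cuts are C1'–B, two O–benzyl bonds, and the O–CH3 bond at C7''. The bromide 11 carries the handle for boron. The triol 9 is the simplest form of the lower half.
- The three hydroxyls of 9 differ strongly: 7''-OH is a vinylogous acid, 4'-OH an ordinary phenol, 5''-OH chelated. They can be addressed one after another without protecting-group detours.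
- The forward steps must methylate 7''-OH selectively and then benzylate exhaustively.

**9 ⇒ 5 + 7 (key disconnection).** The cuts are C8''–C8a'' and C6''–C7''.
- The usual cuts of a flavone (O1''–C2'', C4''–C4a'') leave a 3-arylated phloroacetophenone, and with it the biaryl problem. A cut at C3'–C8'' is the biaryl problem.
- The chosen pair removes the pentasubstituted ring A'' altogether. It leaves the lactone 7, which is nucleophilic at C8'' and electrophilic at C7''. It also leaves the pyranone 5, which is electrophilic at C8a'' and nucleophilic at C6''.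
- The aryl–C8'' bond is the Ar–CH2 bond of 7. O1'' is already bonded to C8a'' in 5, so a 6-aryl isomer cannot arise. 4'-OH is set free by the ring closure.
- A tetracyclic compound is traced to two bicyclic ones, each one or two steps from catalogue compounds.
- The forward reaction must substitute at C2 of 5 without loss of the ring oxygen, and then acylate on carbon rather than on oxygen.

**5 ⇒ 4 ⇒ 1 + 2.** The cuts are two S=O bonds, then O1''–C8a'' and C3''–C2''(=O). The sulfone 5 comes from the sulfide 4. Compound 4 is the cyclised form of triketone 3, which is the product of acylating one acetyl group of the symmetrical ketene dithioacetal 1 with the acid chloride 2. The symmetry of 1 answers the regiochemical question that an unsymmetrical 1,3,5-triketone would pose. The forward reaction needs C-acylation to outrun self-condensation.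

**7 ⇒ 6 and 16 ⇒ 14 ⇒ 13.** Lactone 7 is the dehydrated form of the acid 6, which already carries bromine para to oxygen, at the future C1'. Chromone 16 is cut at O1–C2 and C2–C3 to the acetophenone 14 plus one formyl-level carbon. Compound 14 is the mono-benzyl ether of the symmetrical diol 13, which already has the 7-methoxy group in place.

## Roads not taken

**Alternative 1:** the most obvious cut, C3'–C8''.
- The forward key step is a Suzuki–Miyaura coupling of 5-(benzyloxy)-8-iodo-7-methoxy-2-(4-methoxyphenyl)-4H-chromen-4-one A1 with the (2S)-flavanone pinacol boronate A2, to give 17.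
- The bond is formed between a carbon flanked by two oxygens and a carbon ortho to an alkoxy group. Transmetalation and reductive elimination are therefore slow, and protodeboronation competes.
- The hot aqueous base this calls for acts on the retro-oxa-Michael-prone C2 of A2. The coupling would then have to be moved ahead of ring C, which hands the stereocentre to a chalcone cyclisation with weak enantiocontrol.
- A1 needs a C8-over-C6 selective iodination that depends on the state of 5-O. A2 needs its own selective functionalisation of ring B in the presence of the richer ring A.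
- The chosen plan needs neither halogenation of ring A'' nor a hindered coupling.

**Alternative 2:** the same bond, made biomimetically.
- The forward key step is an oxidative cross-coupling of (2S)-sakuranetin A3 with 5-hydroxy-7-methoxy-2-(4-methoxyphenyl)-4H-chromen-4-one A4, giving 18 directly.
- This is unbeatable in step count, but nothing in the substrates secures the selectivities.
- The phenoxyl species from A3 is reactive at O, C1' and C3'.
- The best nucleophile in the flask is ring A of A3 itself, since ring A'' of A4 is drained by its pyranone. Self-coupling is thus favoured over cross-coupling.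
- In A4, with 5-OH free, C6'' competes with C8''.
- The oxidising medium also meets the unprotected, labile flavanone. The chosen plan replaces these four uncontrolled selectivities by constitution.

**Alternative 3:** ring B is built instead of ring A'', by cutting C2'–C3' and C4'–C5'.
- The forward key step is an inverse-demand Diels–Alder reaction of methyl coumalate A5 with 2-(tert-butyldimethylsilyloxy)-4,6-dimethoxy-1-benzofuran A6. Decarboxylative cycloreversion and opening of the furan ring then give the biaryl A7.
- The idea is of the same rank and also avoids a coupling, but it removes the least substituted ring.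
- A7 still lacks C4'' to C2'' and ring B'''.
- The acyl group would have to choose between C4a'' (ortho to OH) and C6'' (para to OH).
- The flavone would have to be erected in several steps on a crowded phenol. The 5''-O-methyl group would have to be cleaved. The ester would have to be degraded to a handle for C2.
- A6 is itself several steps from catalogue compounds.
- The chosen cut removes the pentasubstituted ring and delivers the flavone complete.

Key step: step 4

Assumption: the sense of induction in step 10 is taken from the quadrant model of (S)-configured biaryl bisphosphine complexes of rhodium with cyclic enones, and the C3'–C8'' axis, for which the SMILES gives no descriptor, is taken as freely rotating.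

## Steps

Step 1
Reactants: 1 3-[bis(methylsulfanyl)methylidene]pentane-2,4-dione; 2 4-methoxybenzoyl chloride
Product: 4 3-acetyl-6-(4-methoxyphenyl)-2-(methylsulfanyl)-4H-pyran-4-one, via open-chain triketone 3 (not isolated)
Conditions: LiN(SiMe3)2 (2.2 equiv) added to 1 + 2, THF, −78 → 0 °C; 1 M HCl; then TFA (cat.), toluene, 80 °C
Reagents that add atoms: none
Why: Crossed Claisen acylation of a methyl ketone enolate by an acid chloride already present in the flask, the second equivalent of base storing 3 as its diketonate; the two acetyl groups of 1 are equivalent, so no regiochemical question arises. Under acid the enol oxygen next to the anisyl group adds to the bis(sulfanyl) carbon and methanethiol leaves (addition-elimination, six-membered ring), the usual fate of 5,5-bis(methylsulfanyl)pent-4-ene-1,3-diones.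

Step 2
Reactants: 4 3-acetyl-6-(4-methoxyphenyl)-2-(methylsulfanyl)-4H-pyran-4-one
Product: 5 3-acetyl-2-(methanesulfonyl)-6-(4-methoxyphenyl)-4H-pyran-4-one
Conditions: mCPBA (2.3 equiv), CH2Cl2, 0 °C → rt; cold aq NaHCO3 wash, used without chromatography
Reagents that add atoms: meta-chloroperoxybenzoic acid, OOC(=O)c1cccc(Cl)c1
Why: Sulfide-to-sulfone oxidation as used on 2-(methylsulfanyl)chromones; the electron-poor ring double bonds, the ketone and the anisyl ether are inert to the peracid at this temperature. The sulfone makes C2 the most electrophilic ring carbon and supplies a nucleofuge far better than the ring oxygen.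

Step 3
Reactants: 6 (5-bromo-2-hydroxyphenyl)acetic acid
Product: 7 5-bromo-1-benzofuran-2(3H)-one
Conditions: TsOH·H2O (cat.), toluene, reflux, azeotropic removal of water
Reagents that add atoms: none
Why: Acid-catalysed lactonisation (5-exo-trig) of a 2-hydroxyphenylacetic acid, driven by removal of water; bromine already sits para to the oxygen, that is at the future C1'.

Step 4
Reactants: 5 3-acetyl-2-(methanesulfonyl)-6-(4-methoxyphenyl)-4H-pyran-4-one; 7 5-bromo-1-benzofuran-2(3H)-one
Product: 9 8-(5-bromo-2-hydroxyphenyl)-5,7-dihydroxy-2-(4-methoxyphenyl)-4H-chromen-4-one, via pyranyl lactone 8 (not isolated)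
Conditions: DBU (3.5 equiv) added last to 5 + 7 (1:1), MeCN, −20 °C → rt, then 60 °C; 1 M HCl
Reagents that add atoms: none
Why: Proposed new method: the 2-oxidobenzofuran formed from 7 (its C3-H is about as acidic as that of a malonate) adds through C3 to C2 of 5, the carbon activated by the ring carbonyl and by the acetyl group, and methanesulfinate leaves (vinylic addition-elimination, known for carbanions on 2-sulfonylchromones), which makes the C8''-C8a'' bond and gives 8. In 8 the acetyl methyl carbon (C6'') lies 1,6 to the lactone carbonyl (C7''); its enolate, reached by proton shuttling from the more stable C8'' anion, is acylated on carbon (Dieckmann type, 6-(enolendo)-exo-trig), the five-membered lactone opens, the 4'-phenoxide departs and the resulting cyclohexenedione tautomerises at once to the 5'',7''-dihydroxyarene, which makes the step irreversible. The closest known types are the Michael-Dieckmann annulations of toluate and phthalide anions with pyranones and chromones and the carbanion-induced ring transformations of pyranones; new is the lactone that serves as carbon nucleophile and as acyl donor in one operation. Ring A'' is the only ring closed, and no stereocentre results because C8'' of 8 becomes trigonal. The first selectivity needed (C2 against C6 of the pyranone, sulfinate against ring-oxygen departure) is secured by the sulfonyl group as the only good nucleofuge, so that O1'' stays on C8a'' and the 8-aryl constitution is the only one possible. The second (C- against O-acylation) is secured by reversibility: attack of the acetyl oxygen on C7'' would give a fused enol lactone that the neighbouring phenoxide reopens, whereas C-acylation ends in an aromatic bis-phenoxide. Self-condensation of 7 is held down by adding the base last and cold, so that the enolate meets the much more electrophilic 5 first.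

Step 5
Reactants: 9 8-(5-bromo-2-hydroxyphenyl)-5,7-dihydroxy-2-(4-methoxyphenyl)-4H-chromen-4-one
Product: 10 8-(5-bromo-2-hydroxyphenyl)-5-hydroxy-7-methoxy-2-(4-methoxyphenyl)-4H-chromen-4-one
Conditions: MeI (1.1 equiv), KHCO3 (1.2 equiv), DMF, rt
Reagents that add atoms: iodomethane, CI
Why: Williamson ether synthesis under acidity control: 7''-OH is a vinylogous carboxylic acid conjugated with C4''=O and the only hydroxyl that hydrogencarbonate ionises, 4'-OH is an ordinary phenol and 5''-OH is locked in a hydrogen bond to C4''=O. The same order of reactivity is used for the 7-O-alkylation of 5,7,4'-trihydroxyflavonoids.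

Step 6
Reactants: 10 8-(5-bromo-2-hydroxyphenyl)-5-hydroxy-7-methoxy-2-(4-methoxyphenyl)-4H-chromen-4-one
Product: 11 5-(benzyloxy)-8-[2-(benzyloxy)-5-bromophenyl]-7-methoxy-2-(4-methoxyphenyl)-4H-chromen-4-one
Conditions: BnBr (3 equiv), K2CO3 (4 equiv), DMF, 70 °C
Reagents that add atoms: benzyl bromide, BrCc1ccccc1
Why: Exhaustive Williamson benzylation; heat and excess reagent bring in the chelated 5''-OH as well. Covering 5''-OH removes an acetylacetonate-like O,O-chelator that could tie up rhodium in step 10, and all benzyl groups leave together at the end.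

Step 7
Reactants: 11 5-(benzyloxy)-8-[2-(benzyloxy)-5-bromophenyl]-7-methoxy-2-(4-methoxyphenyl)-4H-chromen-4-one
Product: 12 {4-(benzyloxy)-3-[5-(benzyloxy)-7-methoxy-2-(4-methoxyphenyl)-4-oxo-4H-chromen-8-yl]phenyl}boronic acid
Conditions: B2(OH)4 (2 equiv), Pd(OAc)2 (2 mol %), XPhos (4 mol %), KOAc (3 equiv), EtOH, 80 °C
Reagents that add atoms: tetrahydroxydiboron, OB(O)B(O)O
Why: Miyaura borylation: zerovalent palladium inserts into the only C-Br bond, and acetate-assisted transmetalation and reductive elimination give the boronic acid directly, the form of boron best precedented for step 10. The ethers, the flavone carbonyl and the C2''=C3'' bond are inert.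

Step 8
Reactants: 13 1-(2,6-dihydroxy-4-methoxyphenyl)ethan-1-one
Product: 14 1-[2-(benzyloxy)-6-hydroxy-4-methoxyphenyl]ethan-1-one
Conditions: BnBr (1.0 equiv), K2CO3 (1.1 equiv), acetone, reflux
Reagents that add atoms: benzyl bromide, BrCc1ccccc1
Why: Williamson mono-benzylation of two equivalent hydroxyls; after the first alkylation the remaining OH is held in a strong hydrogen bond to the acetyl group and reacts much more slowly, so one equivalent of halide stops at 14.

Step 9
Reactants: 14 1-[2-(benzyloxy)-6-hydroxy-4-methoxyphenyl]ethan-1-one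
Product: 16 5-(benzyloxy)-7-methoxy-4H-chromen-4-one, via enaminone 15 (not isolated)
Conditions: Me2NCH(OMe)2 (2.5 equiv), toluene, 100 °C; concentrate; then conc. HCl, CH2Cl2, rt
Reagents that add atoms: N,N-dimethylformamide dimethyl acetal, COC(OC)N(C)C
Why: Standard chromone synthesis: condensation of the acetyl CH3 with the amide acetal gives 15, and acid lets the free phenol add to the enaminone β-carbon and expel dimethylamine (addition-elimination, six-membered ring). The benzyl ether survives brief contact with HCl at room temperature.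

Step 10
Reactants: 12 {4-(benzyloxy)-3-[5-(benzyloxy)-7-methoxy-2-(4-methoxyphenyl)-4-oxo-4H-chromen-8-yl]phenyl}boronic acid; 16 5-(benzyloxy)-7-methoxy-4H-chromen-4-one
Product: 17 5-(benzyloxy)-8-{2-(benzyloxy)-5-[(2S)-5-(benzyloxy)-7-methoxy-4-oxo-3,4-dihydro-2H-chromen-2-yl]phenyl}-7-methoxy-2-(4-methoxyphenyl)-4H-chromen-4-one
Conditions: [RhCl(C2H4)2]2 (2.5 mol %), (S)-MeO-F12-BIPHEP [(S)-6,6'-dimethoxybiphenyl-2,2'-diylbis{bis(3,4,5-trifluorophenyl)phosphine}] (5.5 mol %), aq KOH (20 mol %), toluene/H2O 10:1, 30 °C; 16 in excess (1.5 equiv)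
Reagents that add atoms: none
Why: Hayashi-Miyaura reaction (rhodium-catalysed asymmetric 1,4-addition of an arylboronic acid), a reaction type known on chromones: transmetalation to the hydroxo complex of monovalent rhodium, insertion of C2=C3 into the aryl-rhodium bond and hydrolysis of the oxa-π-allyl species. C2 is set by the ligand alone: the (S)-bisphosphine leaves open the quadrant in which the chromone presents the Re face of C2 to the aryl group, which gives 2S. Boron is unhindered (para to OBn, meta to the flavonyl group), the flavone C2''=C3'' bond is disubstituted at its β-carbon and does not insert, and the weakly basic two-phase medium does not open ring C.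

Step 11
Reactants: 17 5-(benzyloxy)-8-{2-(benzyloxy)-5-[(2S)-5-(benzyloxy)-7-methoxy-4-oxo-3,4-dihydro-2H-chromen-2-yl]phenyl}-7-methoxy-2-(4-methoxyphenyl)-4H-chromen-4-one
Product: 18 target, (2S) enantiomer
Conditions: H2 (1 atm), 10% Pd/C, EtOAc/THF, rt
Reagents that add atoms: none
Why: Hydrogenolysis of three aryl benzyl ethers under neutral conditions, the usual last step of flavanone syntheses; primary benzyl ethers are cleaved faster than the secondary, ring-bound C2-O1 bond, and the flavone C2''=C3'' bond and both carbonyl groups are not reduced at one atmosphere. No acid or base is present, so C2 keeps its S configuration.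

## Compound list

1 | 3-[bis(methylsulfanyl)methylidene]pentane-2,4-dione | CSC(SC)=C(C(C)=O)C(C)=O | starting material
2 | 4-methoxybenzoyl chloride | COc1ccc(cc1)C(Cl)=O | starting material
3 | 4-acetyl-1-(4-methoxyphenyl)-5,5-bis(methylsulfanyl)pent-4-ene-1,3-dione | CSC(SC)=C(C(C)=O)C(=O)CC(=O)c1ccc(OC)cc1 | intermediate
4 | 3-acetyl-6-(4-methoxyphenyl)-2-(methylsulfanyl)-4H-pyran-4-one | O=c1cc(-c2ccc(OC)cc2)oc(SC)c1C(C)=O | intermediate
5 | 3-acetyl-2-(methanesulfonyl)-6-(4-methoxyphenyl)-4H-pyran-4-one | O=c1cc(-c2ccc(OC)cc2)oc(S(C)(=O)=O)c1C(C)=O | intermediate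
6 | (5-bromo-2-hydroxyphenyl)acetic acid | OC(=O)Cc1cc(Br)ccc1O | starting material
7 | 5-bromo-1-benzofuran-2(3H)-one | O=C1Cc2cc(Br)ccc2O1 | intermediate
8 | 3-[3-acetyl-6-(4-methoxyphenyl)-4-oxo-4H-pyran-2-yl]-5-bromo-1-benzofuran-2(3H)-one (C3 configurationally labile) | O=c1cc(-c2ccc(OC)cc2)oc(C2C(=O)Oc3ccc(Br)cc23)c1C(C)=O | intermediate
9 | 8-(5-bromo-2-hydroxyphenyl)-5,7-dihydroxy-2-(4-methoxyphenyl)-4H-chromen-4-one | COc1ccc(cc1)-c1cc(=O)c2c(O)cc(O)c(-c3cc(Br)ccc3O)c2o1 | intermediate
10 | 8-(5-bromo-2-hydroxyphenyl)-5-hydroxy-7-methoxy-2-(4-methoxyphenyl)-4H-chromen-4-one | COc1ccc(cc1)-c1cc(=O)c2c(O)cc(OC)c(-c3cc(Br)ccc3O)c2o1 | intermediate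
11 | 5-(benzyloxy)-8-[2-(benzyloxy)-5-bromophenyl]-7-methoxy-2-(4-methoxyphenyl)-4H-chromen-4-one | COc1ccc(cc1)-c1cc(=O)c2c(OCc3ccccc3)cc(OC)c(-c4cc(Br)ccc4OCc5ccccc5)c2o1 | intermediate
12 | {4-(benzyloxy)-3-[5-(benzyloxy)-7-methoxy-2-(4-methoxyphenyl)-4-oxo-4H-chromen-8-yl]phenyl}boronic acid | COc1ccc(cc1)-c1cc(=O)c2c(OCc3ccccc3)cc(OC)c(-c4cc(B(O)O)ccc4OCc5ccccc5)c2o1 | intermediate
13 | 1-(2,6-dihydroxy-4-methoxyphenyl)ethan-1-one | CC(=O)c1c(O)cc(OC)cc1O | starting material
14 | 1-[2-(benzyloxy)-6-hydroxy-4-methoxyphenyl]ethan-1-one | CC(=O)c1c(O)cc(OC)cc1OCc1ccccc1 | intermediate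
15 | (E)-1-[2-(benzyloxy)-6-hydroxy-4-methoxyphenyl]-3-(dimethylamino)prop-2-en-1-one | CN(C)/C=C/C(=O)c1c(O)cc(OC)cc1OCc1ccccc1 | intermediate
16 | 5-(benzyloxy)-7-methoxy-4H-chromen-4-one | O=c1ccoc2cc(OC)cc(OCc3ccccc3)c12 | intermediate
17 | 5-(benzyloxy)-8-{2-(benzyloxy)-5-[(2S)-5-(benzyloxy)-7-methoxy-4-oxo-3,4-dihydro-2H-chromen-2-yl]phenyl}-7-methoxy-2-(4-methoxyphenyl)-4H-chromen-4-one | COc1ccc(-c2cc(=O)c3c(OCc9ccccc9)cc(OC)c(-c4cc([C@@H]5CC(=O)c6c(OCc7ccccc7)cc(OC)cc6O5)ccc4OCc8ccccc8)c3o2)cc1 | intermediate
18 | target, (2S) | COc1ccc(-c2cc(=O)c3c(O)cc(OC)c(-c4cc([C@@H]5CC(=O)c6c(O)cc(OC)cc6O5)ccc4O)c3o2)cc1 | target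

## Step count and least certain steps

Total step count: 11. Longest linear sequence: 8 (steps 1, 2, 4, 5, 6, 7, 10, 11).

**Step 4 (key step, proposed new method).**
- Most likely failure: the sequence stalls after the substitution. The charge of the deprotonated intermediate 8 is delocalised into the lactone carbonyl and makes it a poor acyl donor. Ring closure may then be outrun by intermolecular acyl transfer or by hydrolytic opening of the lactone. Opening of the pyranone by loss of O1'' is a second possible leak.
- Fallback with known chemistry, from 2 back to 10. Commercial 1-(2-hydroxy-4,6-dimethoxyphenyl)ethan-1-one is iodinated next to the free hydroxyl (NIS, cat. TFA, MeCN) to 1-(2-hydroxy-3-iodo-4,6-dimethoxyphenyl)ethan-1-one F1. Its dilithium salt [LiN(SiMe3)2, THF] is C-acylated by 2 to 1-(2-hydroxy-3-iodo-4,6-dimethoxyphenyl)-3-(4-methoxyphenyl)propane-1,3-dione F2. H2SO4 in AcOH closes this to 8-iodo-5,7-dimethoxy-2-(4-methoxyphenyl)-4H-chromen-4-one F3. BCl3 (CH2Cl2, −20 °C) removes only the methyl group peri to the carbonyl and gives 5-hydroxy-8-iodo-7-methoxy-2-(4-methoxyphenyl)-4H-chromen-4-one F4. Suzuki–Miyaura coupling of F4 with commercial (5-bromo-2-hydroxyphenyl)boronic acid [Pd(PPh3)4, K2CO3, dioxane/H2O], in which zerovalent palladium inserts into C–I before C–Br, returns to 10.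

**Step 1.**
- Most likely failure: self-condensation. The enolate of 1 is also a good nucleophile for the bis(sulfanyl) carbon of a second molecule of 1. O-acylation of the crowded, cross-conjugated enolate may compete with C-acylation.
- Fallback, from 2 back to 4, which brings in the acetyl group last. The less crowded commercial 4,4-bis(methylsulfanyl)but-3-en-2-one is deprotonated [LiN(SiMe3)2] and acylated by 2 to 1-(4-methoxyphenyl)-5,5-bis(methylsulfanyl)pent-4-ene-1,3-dione F5. Acid closes this to 2-(4-methoxyphenyl)-6-(methylsulfanyl)-4H-pyran-4-one F6. NIS iodinates the nucleophilic β-carbon of the ketene O,S-acetal unit to 3-iodo-6-(4-methoxyphenyl)-2-(methylsulfanyl)-4H-pyran-4-one F7. Stille coupling with tributyl(1-ethoxyvinyl)stannane [PdCl2(PPh3)2, toluene, 90 °C] gives 3-(1-ethoxyethenyl)-6-(4-methoxyphenyl)-2-(methylsulfanyl)-4H-pyran-4-one F8. Dilute HCl hydrolyses F8 to 4.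

**Step 5.**
- Most likely failure: loss of site selectivity. 7''-OH is crowded by the aryl group on C8''. Alkylation at the less acidic but more nucleophilic 4'-oxygen, or double alkylation, may therefore compete.
- Fallback, from 9 back to 10, which replaces selective alkylation by selective deprotection. Ac2O and pyridine give the triacetate 8-[2-(acetyloxy)-5-bromophenyl]-2-(4-methoxyphenyl)-4-oxo-4H-chromene-5,7-diyl diacetate F9. Thiophenol and imidazole in NMP at 0 °C remove only the most activated ester, that of the vinylogous acid at C7''. This is a known selectivity of flavonoid peracetates, and it gives 8-[2-(acetyloxy)-5-bromophenyl]-7-hydroxy-2-(4-methoxyphenyl)-4-oxo-4H-chromen-5-yl acetate F10. A Mitsunobu reaction with methanol (PPh3, DIAD) gives 8-[2-(acetyloxy)-5-bromophenyl]-7-methoxy-2-(4-methoxyphenyl)-4-oxo-4H-chromen-5-yl acetate F11. K2CO3 in methanol removes both acetates and returns to 10.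

**Step 10.**
- Most likely failure: slow insertion of the electron-rich 5,7-dialkoxychromone, so that protodeboronation of the valuable boronic acid overtakes the addition. Erosion of the enantiomeric purity by reversible ring opening over a long reaction time is a second concern.
- Fallback, from 12 and 16 back to 17, which moves stereocontrol from bond formation to a resolution. Catalysis by cationic divalent palladium [Pd(OCOCF3)2, 2,2'-bipyridine, aq MeOH, 60 °C] is more forcing. It adds 12 to 16 without stereocontrol and gives racemic 5-(benzyloxy)-8-{2-(benzyloxy)-5-[5-(benzyloxy)-7-methoxy-4-oxo-3,4-dihydro-2H-chromen-2-yl]phenyl}-7-methoxy-2-(4-methoxyphenyl)-4H-chromen-4-one F12. Kinetic resolution follows by asymmetric transfer hydrogenation {RuCl(p-cymene)[(R,R)-TsDPEN], HCO2H/Et3N}, a process known for racemic flavanones. It reduces the 2R ketone to the cis alcohol 5-(benzyloxy)-8-{2-(benzyloxy)-5-[(2R,4R)-5-(benzyloxy)-4-hydroxy-7-methoxy-3,4-dihydro-2H-chromen-2-yl]phenyl}-7-methoxy-2-(4-methoxyphenyl)-4H-chromen-4-one F13 and leaves the 2S ketone 17, which is separated by chromatography.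

## Further compounds

F1 | step 4 | 1-(2-hydroxy-3-iodo-4,6-dimethoxyphenyl)ethan-1-one | CC(=O)c1c(O)c(I)c(OC)cc1OC
F2 | step 4 | 1-(2-hydroxy-3-iodo-4,6-dimethoxyphenyl)-3-(4-methoxyphenyl)propane-1,3-dione | COc1ccc(cc1)C(=O)CC(=O)c1c(O)c(I)c(OC)cc1OC
F3 | step 4 | 8-iodo-5,7-dimethoxy-2-(4-methoxyphenyl)-4H-chromen-4-one | COc1ccc(cc1)-c1cc(=O)c2c(OC)cc(OC)c(I)c2o1
F4 | step 4 | 5-hydroxy-8-iodo-7-methoxy-2-(4-methoxyphenyl)-4H-chromen-4-one | COc1ccc(cc1)-c1cc(=O)c2c(O)cc(OC)c(I)c2o1
F5 | step 1 | 1-(4-methoxyphenyl)-5,5-bis(methylsulfanyl)pent-4-ene-1,3-dione | COc1ccc(cc1)C(=O)CC(=O)C=C(SC)SC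
F6 | step 1 | 2-(4-methoxyphenyl)-6-(methylsulfanyl)-4H-pyran-4-one | O=c1cc(SC)oc(-c2ccc(OC)cc2)c1
F7 | step 1 | 3-iodo-6-(4-methoxyphenyl)-2-(methylsulfanyl)-4H-pyran-4-one | O=c1cc(-c2ccc(OC)cc2)oc(SC)c1I
F8 | step 1 | 3-(1-ethoxyethenyl)-6-(4-methoxyphenyl)-2-(methylsulfanyl)-4H-pyran-4-one | O=c1cc(-c2ccc(OC)cc2)oc(SC)c1C(=C)OCC
F9 | step 5 | 8-[2-(acetyloxy)-5-bromophenyl]-2-(4-methoxyphenyl)-4-oxo-4H-chromene-5,7-diyl diacetate | COc1ccc(cc1)-c1cc(=O)c2c(OC(C)=O)cc(OC(C)=O)c(-c3cc(Br)ccc3OC(C)=O)c2o1
F10 | step 5 | 8-[2-(acetyloxy)-5-bromophenyl]-7-hydroxy-2-(4-methoxyphenyl)-4-oxo-4H-chromen-5-yl acetate | COc1ccc(cc1)-c1cc(=O)c2c(OC(C)=O)cc(O)c(-c3cc(Br)ccc3OC(C)=O)c2o1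
F11 | step 5 | 8-[2-(acetyloxy)-5-bromophenyl]-7-methoxy-2-(4-methoxyphenyl)-4-oxo-4H-chromen-5-yl acetate | COc1ccc(cc1)-c1cc(=O)c2c(OC(C)=O)cc(OC)c(-c3cc(Br)ccc3OC(C)=O)c2o1
F12 | step 10 | racemic 5-(benzyloxy)-8-{2-(benzyloxy)-5-[5-(benzyloxy)-7-methoxy-4-oxo-3,4-dihydro-2H-chromen-2-yl]phenyl}-7-methoxy-2-(4-methoxyphenyl)-4H-chromen-4-one | COc1ccc(-c2cc(=O)c3c(OCc9ccccc9)cc(OC)c(-c4cc(C5CC(=O)c6c(OCc7ccccc7)cc(OC)cc6O5)ccc4OCc8ccccc8)c3o2)cc1
F13 | step 10 | 5-(benzyloxy)-8-{2-(benzyloxy)-5-[(2R,4R)-5-(benzyloxy)-4-hydroxy-7-methoxy-3,4-dihydro-2H-chromen-2-yl]phenyl}-7-methoxy-2-(4-methoxyphenyl)-4H-chromen-4-one | COc1ccc(-c2cc(=O)c3c(OCc9ccccc9)cc(OC)c(-c4cc([C@H]5C[C@@H](O)c6c(OCc7ccccc7)cc(OC)cc6O5)ccc4OCc8ccccc8)c3o2)cc1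
A1 | alternative 1 | 5-(benzyloxy)-8-iodo-7-methoxy-2-(4-methoxyphenyl)-4H-chromen-4-one | COc1ccc(cc1)-c1cc(=O)c2c(OCc3ccccc3)cc(OC)c(I)c2o1
A2 | alternative 1 | (2S)-5-(benzyloxy)-2-[4-(benzyloxy)-3-(4,4,5,5-tetramethyl-1,3,2-dioxaborolan-2-yl)phenyl]-7-methoxy-2,3-dihydro-4H-chromen-4-one | CC1(C)OB(OC1(C)C)c1cc(ccc1OCc1ccccc1)[C@@H]1CC(=O)c2c(OCc3ccccc3)cc(OC)cc2O1
A3 | alternative 2 | (2S)-sakuranetin, (2S)-5-hydroxy-2-(4-hydroxyphenyl)-7-methoxy-2,3-dihydro-4H-chromen-4-one | Oc1ccc(cc1)[C@@H]1CC(=O)c2c(O)cc(OC)cc2O1
A4 | alternative 2 | 5-hydroxy-7-methoxy-2-(4-methoxyphenyl)-4H-chromen-4-one | COc1ccc(cc1)-c1cc(=O)c2c(O)cc(OC)cc2o1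
A5 | alternative 3 | methyl coumalate, methyl 2-oxo-2H-pyran-5-carboxylate | COC(=O)c1ccc(=O)oc1
A6 | alternative 3 | 2-(tert-butyldimethylsilyloxy)-4,6-dimethoxy-1-benzofuran | COc1cc(OC)c2cc(O[Si](C)(C)C(C)(C)C)oc2c1
A7 | alternative 3 | methyl 4-[(tert-butyldimethylsilyl)oxy]-3-(2-hydroxy-4,6-dimethoxyphenyl)benzoate | COC(=O)c1ccc(O[Si](C)(C)C(C)(C)C)c(c1)-c1c(O)cc(OC)cc1OC
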